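**Strategy.** The target is cut at the C7–prenyl bond and at C1–C8. The ring C1–C8–C7–C6–C5–C9 of the bicyclo[3.3.1]nonane, with prenyl on C7 and methyl plus 4-methylpent-3-enyl on C8, is read as an E-geranyl chain on C5 that has taken up a dimethylallyl cation at C7 and been trapped at C8 by the enol carbon C1. A cyclising aromatic prenyltransferase should make both bonds, the ring and the stereocentres C1, C7 and C8 in one operation. Its substrate is the (S)-configured dearomatised acylphloroglucinol carrying prenyl and geranyl on C5, prenyl on C1 and the free 2,4,5-trihydroxybenzoyl group on C3, built by desymmetrising Pd-catalysed geranylation.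

Key step: step 9

**Remarks and assumptions (chemistry)**
- Locants C1–C9 follow the bicyclic numbering of the target: C1 and C5 are bridgeheads, C2–C3–C4 is the aroyl-dione bridge, C9 is the bridging ketone. In the monocyclic dienone names, C6 is the later C5. CIP descriptors refer to the tautomers drawn in the SMILES.
- The dearomatised intermediates are written as enolised dienones (one ring ketone, two enols), not as all-keto triketones.
- The aroyl oxygens are carried as methoxymethyl (MOM) acetals from 2,4,5-trihydroxybenzaldehyde. Aryl methyl ethers are avoided because cleaving three of them late would not spare four trisubstituted olefins and a gem-diallyl dienone.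
- 1,3,5-Tris(benzyloxy)benzene (3) and dimethylallyl diphosphate (15, used as its ammonium salt) are taken as purchasable.
- The sense of induction of the Trost ligand in step 7 is not predicted. Both antipodes are commercial, and the one that gives the 6S product is to be identified on the first run.
- The enzyme of step 9 is assumed to be a UbiA-type cyclising prenyltransferase from a guttiferone-producing Clusiaceae plant or an evolved homologue, expressed in yeast.
- Compounds 14 and 16 contain an air-sensitive hydroxyquinol and are handled under argon.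

**Route**

Step 1
Reactants: 1 2,4,5-trihydroxybenzaldehyde
Product: 2 2,4,5-tris(methoxymethoxy)benzaldehyde
Conditions: MOMCl (4.5 equiv), i-Pr2NEt, DMF, 0 → 40 °C, Ar
Reagents that add atoms: chloromethyl methyl ether, COCCl
Why: Williamson-type O-alkylation of all three phenols gives acetals that mask the oxidation-prone hydroxyquinol and withstand organolithium, hydrogenolysis, aqueous KOH and Pd(0).

Step 2
Reactants: 3 1,3,5-tris(benzyloxy)benzene; 2 2,4,5-tris(methoxymethoxy)benzaldehyde
Product: 5 [2,4,6-tris(benzyloxy)phenyl][2,4,5-tris(methoxymethoxy)phenyl]methanol (racemic), via aryllithium 4 (not isolated)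
Conditions: n-BuLi, TMEDA, THF, 0 °C; then 2, −78 → 0 °C; H2O
Reagents that add atoms: none
Why: Directed ortho-metalation between two benzyloxy groups gives aryllithium 4, whose 1,2-addition to the non-enolisable aldehyde forms the diaryl carbinol; the new carbinol centre is racemic and is erased in step 3.

Step 3
Reactants: 5 [2,4,6-tris(benzyloxy)phenyl][2,4,5-tris(methoxymethoxy)phenyl]methanol
Product: 6 [2,4,6-tris(benzyloxy)phenyl][2,4,5-tris(methoxymethoxy)phenyl]methanone
Conditions: IBX, DMSO, rt
Reagents that add atoms: none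
Why: IBX oxidation of the doubly benzylic secondary alcohol gives the diaryl ketone without the strong acid that would ionise the electron-rich benzhydrol or cleave the acetals.

Step 4
Reactants: 6 [2,4,6-tris(benzyloxy)phenyl][2,4,5-tris(methoxymethoxy)phenyl]methanone
Product: 7 [2,4,5-tris(methoxymethoxy)phenyl](2,4,6-trihydroxyphenyl)methanone
Conditions: H2 (1 atm), 10% Pd/C, EtOAc–MeOH, rt
Reagents that add atoms: none
Why: Catalytic hydrogenolysis removes the three benzyl ethers while the MOM acetals are inert and the ketone, a vinylogous acid chelated by the freed ortho-hydroxyls, resists reduction.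

Step 5
Reactants: 7 [2,4,5-tris(methoxymethoxy)phenyl](2,4,6-trihydroxyphenyl)methanone; 8 prenyl bromide
Product: 9 [2,4,6-trihydroxy-3,5-bis(3-methylbut-2-en-1-yl)phenyl][2,4,5-tris(methoxymethoxy)phenyl]methanone
Conditions: 8 (2.1 equiv), 10% aq. KOH, 0 °C, Ar; then AcOH to pH 6
Reagents that add atoms: none
Why: Twofold SN2 C-alkylation of the water-solvated phloroglucinolate at its two free ring carbons, the classical prenylation of acylphloroglucinols, gives the Cs-symmetric diprenyl compound; the acetals are stable to cold aqueous base and no stereocentre is formed.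

Step 6
Reactants: 10 geraniol
Product: 11 (2E)-3,7-dimethylocta-2,6-dien-1-yl methyl carbonate
Conditions: ClCO2Me, pyridine, CH2Cl2, 0 °C
Reagents that add atoms: methyl chloroformate, COC(=O)Cl
Why: O-acylation of the primary allylic alcohol installs the carbonate leaving group needed for base-free ionisation by Pd(0) and leaves the E olefin untouched.

Step 7
Reactants: 9 [2,4,6-trihydroxy-3,5-bis(3-methylbut-2-en-1-yl)phenyl][2,4,5-tris(methoxymethoxy)phenyl]methanone; 11 (2E)-3,7-dimethylocta-2,6-dien-1-yl methyl carbonate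
Product: 12 (6S)-6-[(2E)-3,7-dimethylocta-2,6-dien-1-yl]-3,5-dihydroxy-2,6-bis(3-methylbut-2-en-1-yl)-4-[2,4,5-tris(methoxymethoxy)benzoyl]cyclohexa-2,4-dien-1-one
Conditions: Pd2(dba)3·CHCl3 (2.5 mol %), (R,R)- or (S,S)-DACH-phenyl Trost ligand (7.5 mol %, antipode giving 6S), THF, −20 °C, Ar
Reagents that add atoms: none
Why: In this Tsuji–Trost asymmetric allylic alkylation with dearomatisation, decarboxylative ionisation of 11 gives a π-geranyl-Pd complex and methoxide, the phloroglucinolate of 9 attacks the unsubstituted allyl terminus through a prenyl-bearing ring carbon (linear product, E geometry kept, O-allylation reversible), and because the two faces of this carbon are enantiotopic in Cs-symmetric 9 the chiral ligand pocket selects one of them and so sets the quaternary centre C6 (later C5) as S.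

Step 8
Reactants: 12 (6S)-6-[(2E)-3,7-dimethylocta-2,6-dien-1-yl]-3,5-dihydroxy-2,6-bis(3-methylbut-2-en-1-yl)-4-[2,4,5-tris(methoxymethoxy)benzoyl]cyclohexa-2,4-dien-1-one
Product: 14 (6S)-6-[(2E)-3,7-dimethylocta-2,6-dien-1-yl]-3,5-dihydroxy-2,6-bis(3-methylbut-2-en-1-yl)-4-(2,4,5-trihydroxybenzoyl)cyclohexa-2,4-dien-1-one, via pentasilyl ether 13 (not isolated)
Conditions: TMSOTf, 2,2′-bipyridyl, MeCN, 0 °C → rt; then degassed H2O, rt, Ar
Reagents that add atoms: none
Why: Silyl triflate–bipyridyl exchange turns each aryl MOM ether into an aryl TMS ether (and the enols into TMS enol ethers) under non-protic, buffered conditions that do not protonate the four trisubstituted olefins, and water then frees phenols and enols; the quaternary stereocentre has no α-hydrogen and cannot epimerise.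

Step 9
Reactants: 14 (6S)-6-[(2E)-3,7-dimethylocta-2,6-dien-1-yl]-3,5-dihydroxy-2,6-bis(3-methylbut-2-en-1-yl)-4-(2,4,5-trihydroxybenzoyl)cyclohexa-2,4-dien-1-one; 15 dimethylallyl diphosphate
Product: 16 (1S,5S,7R,8S)-4-hydroxy-8-methyl-1,5,7-tris(3-methylbut-2-en-1-yl)-8-(4-methylpent-3-en-1-yl)-3-(2,4,5-trihydroxybenzoyl)bicyclo[3.3.1]non-3-ene-2,9-dione
Conditions: recombinant UbiA-type cyclising aromatic prenyltransferase (yeast microsomes), MgCl2, Tris–HCl pH 7.5, Na ascorbate, 2% DMSO, 30 °C, Ar; EtOAc extraction, prep. HPLC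
Reagents that add atoms: none
Why: Proposed new method: Mg2+-assisted ionisation of 15 in the active site gives the dimethylallyl cation, which adds to C7 of the E-configured C5 geranyl olefin of bound 14 (Markovnikov, tertiary cation at C8) while the enolate carbon C1 collapses onto C8, so that the C7–prenyl and C1–C8 bonds form together; the closest known reaction type is the cyclising C-prenylation of gem-diprenylated acylphloroglucinols by UbiA-type aromatic prenyltransferases, and in flask chemistry the cation–olefin cyclisation terminated by an enol carbon, neither of which has been shown for a geranyl chain or this aroyl group. Ring C1–C8–C7–C6–C5–C9 closes in a 6-endo-trig mode with respect to the C7=C8 olefin through a chair. C7 (R) and C8 (S) follow from anti addition across the E olefin with the incoming prenyl equatorial, which leaves prenyl and 4-methylpent-3-enyl trans-diequatorial and the C8 methyl axial. C1 (S) is fixed by the existing C5 (S) centre, because the one-carbon C9 bridge lets C1 reach C8 only on the face of the triketone ring that carries the geranyl chain. The step needs C7 selectivity among four trisubstituted olefins and C1 selectivity over C3 and the enol oxygens, which the binding pocket has to provide as it does for native substrates, while the substrate itself supplies the E geometry and the C5 configuration.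

**Compound list**

1 | 2,4,5-trihydroxybenzaldehyde | O=Cc1cc(O)c(O)cc1O | starting material
2 | 2,4,5-tris(methoxymethoxy)benzaldehyde | COCOc1cc(OCOC)c(C=O)cc1OCOC | intermediate
3 | 1,3,5-tris(benzyloxy)benzene | c1ccc(COc2cc(OCc3ccccc3)cc(OCc3ccccc3)c2)cc1 | starting material
4 | [2,4,6-tris(benzyloxy)phenyl]lithium (formed in the flask, not isolated) | [Li]c1c(OCc2ccccc2)cc(OCc2ccccc2)cc1OCc1ccccc1 | intermediate
5 | [2,4,6-tris(benzyloxy)phenyl][2,4,5-tris(methoxymethoxy)phenyl]methanol, racemic | OC(c1c(OCc2ccccc2)cc(OCc2ccccc2)cc1OCc1ccccc1)c1cc(OCOC)c(OCOC)cc1OCOC | intermediate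
6 | [2,4,6-tris(benzyloxy)phenyl][2,4,5-tris(methoxymethoxy)phenyl]methanone | O=C(c1c(OCc2ccccc2)cc(OCc2ccccc2)cc1OCc1ccccc1)c1cc(OCOC)c(OCOC)cc1OCOC | intermediate
7 | [2,4,5-tris(methoxymethoxy)phenyl](2,4,6-trihydroxyphenyl)methanone | O=C(c1c(O)cc(O)cc1O)c1cc(OCOC)c(OCOC)cc1OCOC | intermediate
8 | prenyl bromide (1-bromo-3-methylbut-2-ene) | CC(C)=CCBr | starting material
9 | [2,4,6-trihydroxy-3,5-bis(3-methylbut-2-en-1-yl)phenyl][2,4,5-tris(methoxymethoxy)phenyl]methanone (Cs-symmetric, achiral) | CC(C)=CCc1c(O)c(CC=C(C)C)c(O)c(C(=O)c2cc(OCOC)c(OCOC)cc2OCOC)c1O | intermediate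
10 | geraniol, (2E)-3,7-dimethylocta-2,6-dien-1-ol | CC(C)=CCC/C(C)=C/CO | starting material
11 | (2E)-3,7-dimethylocta-2,6-dien-1-yl methyl carbonate | CC(C)=CCC/C(C)=C/COC(=O)OC | intermediate
12 | (6S)-6-[(2E)-3,7-dimethylocta-2,6-dien-1-yl]-3,5-dihydroxy-2,6-bis(3-methylbut-2-en-1-yl)-4-[2,4,5-tris(methoxymethoxy)benzoyl]cyclohexa-2,4-dien-1-one | CC(C)=CCC/C(C)=C/C[C@]2(CC=C(C)C)C(=O)C(CC=C(C)C)=C(O)C(C(=O)c1cc(OCOC)c(OCOC)cc1OCOC)=C2O | intermediate
13 | pentakis(trimethylsilyl) ether of 14 (three aryl and two enol oxygens silylated; formed in the flask, not isolated) | CC(C)=CCC/C(C)=C/C[C@]2(CC=C(C)C)C(=O)C(CC=C(C)C)=C(O[Si](C)(C)C)C(C(=O)c1cc(O[Si](C)(C)C)c(O[Si](C)(C)C)cc1O[Si](C)(C)C)=C2O[Si](C)(C)C | intermediate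
14 | (6S)-6-[(2E)-3,7-dimethylocta-2,6-dien-1-yl]-3,5-dihydroxy-2,6-bis(3-methylbut-2-en-1-yl)-4-(2,4,5-trihydroxybenzoyl)cyclohexa-2,4-dien-1-one (key-step precursor) | CC(C)=CCC/C(C)=C/C[C@]2(CC=C(C)C)C(=O)C(CC=C(C)C)=C(O)C(C(=O)c1cc(O)c(O)cc1O)=C2O | intermediate
15 | dimethylallyl diphosphate | CC(C)=CCOP(=O)(O)OP(=O)(O)O | starting material
16 | (1S,5S,7R,8S)-4-hydroxy-8-methyl-1,5,7-tris(3-methylbut-2-en-1-yl)-8-(4-methylpent-3-en-1-yl)-3-(2,4,5-trihydroxybenzoyl)bicyclo[3.3.1]non-3-ene-2,9-dione | CC(C)=CCC[C@@]1(C)[C@H](CC=C(C)C)C[C@]2(CC=C(C)C)C(=O)[C@@]1(CC=C(C)C)C(=O)C(C(=O)c1cc(O)c(O)cc1O)=C2O | target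

**Count**

Total steps: 9. Longest linear sequence: 8 steps (steps 1, 2, 3, 4, 5, 7, 8, 9); step 6 is a one-step side branch.

**Steps most likely to fail**

1. Step 9 (Proposed new method). The enzyme may not turn over the geranyl substrate. The prenyl cation may be delivered to another olefin, to C3 or to oxygen. The C8 cation may be quenched by water or lose a proton before C1 closes.

   Fallback (known chemistry, sets out from 9, returns at 16): the ring C1–C8–C7–C6–C5–C9 is built by alkylative dearomatisation–annulation instead, forming C5–C6 and C1–C8 with a formyl handle on C7. The reagent (3,3-diethoxyprop-1-en-2-yl)lithium F1 is made from 2-bromo-3,3-diethoxyprop-1-ene (C=C(Br)C(OCC)OCC) and t-BuLi at −78 °C. It is added to 6-methylhept-5-en-2-one (CC(=O)CCC=C(C)C) to give 2-(diethoxymethyl)-3,7-dimethylocta-1,6-dien-3-ol F2. Acetylation (Ac2O, DMAP, Et3N) gives 2-(diethoxymethyl)-3,7-dimethylocta-1,6-dien-3-yl acetate F3, and mild acetal hydrolysis (oxalic acid on wet silica) gives the α-methylene aldehyde 3,7-dimethyl-2-methylidene-1-oxooct-6-en-3-yl acetate F4.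

   Under a cinchona-derived phase-transfer catalyst with CsOH·H2O in CH2Cl2 at low temperature, C5 of 9 should add to the methylene of F4, acetate should leave, and C1 should close onto C8 by intramolecular Michael addition. After base equilibration (retro-aldol of any adamantane-type aldol adduct, C7 epimerisation to the equatorial aldehyde) this should give the 7-formyl bicyclic trione tris-MOM ether F5. The catalyst antipode is chosen for 1S,5S. This route does not control C8 as the enzyme would: the C8 epimer has to be separated and can be re-equilibrated by retro-Michael/Michael addition.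

   Vinylmagnesium bromide then gives the 7-(1-hydroxyprop-2-enyl) compound F6. Acetylation, with methanolic NaHCO3 work-up to cleave the transient enol acetate, gives the 7-(1-acetoxyprop-2-enyl) compound F7. Tsuji formate reduction (Pd2(dba)3, PBu3, HCO2NH4) gives the 7-allyl compound F8, and cross-metathesis with 2-methyl-2-butene (Grubbs II) gives the target's tris(methoxymethyl) ether F9. TMSOTf/2,2′-bipyridyl, then water, as in step 8, proceeds through the tetrakis(trimethylsilyl) derivative F10 to 16.

2. Step 7. Discrimination of the enantiotopic faces of the ring carbons may be poor. Attack may occur at the substituted allyl terminus, or the E geometry may scramble through η3–η1–η3 isomerisation. O-geranylation may persist. Pd(0) may re-ionise the product, eroding the ee or exchanging allyl groups.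

   Fallback (sets out from 9, returns at 12): 9 is C-geranylated without a metal, using geranyl bromide (CC(C)=CCC/C(C)=C/CBr) in cold aqueous KOH. This is an SN2 reaction at the primary bromide, so the E geometry is retained and the allyl groups cannot scramble. It gives racemic 6-geranyl-3,5-dihydroxy-2,6-diprenyl-4-[2,4,5-tris(methoxymethoxy)benzoyl]cyclohexa-2,4-dien-1-one F11. Preparative chiral SFC, or crystallisation of a diastereomeric salt of the acidic enol with a chiral amine, then delivers the (S)-enantiomer 12.

3. Step 8. Acetal exchange may be incomplete at the chelated 2′-position. The Lewis acid may induce cyclisation of the enol oxygens onto the C5 side chains. The freed hydroxyquinol may oxidise in air during work-up.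

   Fallback (sets out from 9, returns at 14): the order is changed so that no dearomatised ring or geranyl chain is exposed to deprotection. The acetals of 9 are cleaved at the aromatic stage (HCl in MeOH, 40 °C, Ar) to [2,4,6-trihydroxy-3,5-bis(3-methylbut-2-en-1-yl)phenyl](2,4,5-trihydroxyphenyl)methanone F12. The Pd-catalysed geranylation of step 7 is then run on F12 with 11 and should give 14 directly. The acylphloroglucinol ring is the most acidic and most C-nucleophilic part, and any aryl geranyl ether formed on the hydroxyquinol should be re-ionised by Pd(0).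

**Further compounds**

F1 | step 9 | (3,3-diethoxyprop-1-en-2-yl)lithium | [Li]C(=C)C(OCC)OCC
F2 | step 9 | 2-(diethoxymethyl)-3,7-dimethylocta-1,6-dien-3-ol (racemic) | CCOC(OCC)C(=C)C(C)(O)CCC=C(C)C
F3 | step 9 | 2-(diethoxymethyl)-3,7-dimethylocta-1,6-dien-3-yl acetate (racemic) | CCOC(OCC)C(=C)C(C)(OC(C)=O)CCC=C(C)C
F4 | step 9 | 3,7-dimethyl-2-methylidene-1-oxooct-6-en-3-yl acetate (racemic) | C=C(C=O)C(C)(OC(C)=O)CCC=C(C)C
F5 | step 9 | 7-formyl analogue of F9 (formyl equatorial on C7, other centres as in 16) | CC(C)=CCC[C@@]1(C)[C@H](C=O)C[C@]2(CC=C(C)C)C(=O)[C@@]1(CC=C(C)C)C(=O)C(C(=O)c1cc(OCOC)c(OCOC)cc1OCOC)=C2O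
F6 | step 9 | 7-(1-hydroxyprop-2-enyl) analogue of F9 (carbinol epimers) | CC(C)=CCC[C@@]1(C)[C@H](C(O)C=C)C[C@]2(CC=C(C)C)C(=O)[C@@]1(CC=C(C)C)C(=O)C(C(=O)c1cc(OCOC)c(OCOC)cc1OCOC)=C2O
F7 | step 9 | 7-(1-acetoxyprop-2-enyl) analogue of F9 (epimers at the acetoxy carbon) | CC(C)=CCC[C@@]1(C)[C@H](C(OC(C)=O)C=C)C[C@]2(CC=C(C)C)C(=O)[C@@]1(CC=C(C)C)C(=O)C(C(=O)c1cc(OCOC)c(OCOC)cc1OCOC)=C2O
F8 | step 9 | 7-allyl analogue of F9 | CC(C)=CCC[C@@]1(C)[C@H](CC=C)C[C@]2(CC=C(C)C)C(=O)[C@@]1(CC=C(C)C)C(=O)C(C(=O)c1cc(OCOC)c(OCOC)cc1OCOC)=C2O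
F9 | step 9 | 2′,4′,5′-tris(methoxymethyl) ether of the target | CC(C)=CCC[C@@]1(C)[C@H](CC=C(C)C)C[C@]2(CC=C(C)C)C(=O)[C@@]1(CC=C(C)C)C(=O)C(C(=O)c1cc(OCOC)c(OCOC)cc1OCOC)=C2O
F10 | step 9 | tetrakis(trimethylsilyl) ether of the target (three aryl and one enol oxygen; formed in the flask) | CC(C)=CCC[C@@]1(C)[C@H](CC=C(C)C)C[C@]2(CC=C(C)C)C(=O)[C@@]1(CC=C(C)C)C(=O)C(C(=O)c1cc(O[Si](C)(C)C)c(O[Si](C)(C)C)cc1O[Si](C)(C)C)=C2O[Si](C)(C)C
F11 | step 7 | racemic 6-[(2E)-3,7-dimethylocta-2,6-dien-1-yl]-3,5-dihydroxy-2,6-bis(3-methylbut-2-en-1-yl)-4-[2,4,5-tris(methoxymethoxy)benzoyl]cyclohexa-2,4-dien-1-one | CC(C)=CCC/C(C)=C/CC2(CC=C(C)C)C(=O)C(CC=C(C)C)=C(O)C(C(=O)c1cc(OCOC)c(OCOC)cc1OCOC)=C2O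
F12 | step 8 | [2,4,6-trihydroxy-3,5-bis(3-methylbut-2-en-1-yl)phenyl](2,4,5-trihydroxyphenyl)methanone | CC(C)=CCc1c(O)c(CC=C(C)C)c(O)c(C(=O)c2cc(O)c(O)cc2O)c1O
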